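All three C2–C1′ bonds (pyran ring C to ring B) are cut at once: each C2 lies next to O1 and carries the same 4-hydroxyphenyl ring, trans to the C4 aryl in units 1 and 2 and cis to O3 in units 2 and 3. One threefold oxocarbenium C-arylation of a tris(chroman-2-yl acetate) with a 4-benzyloxyphenyl boron nucleophile adds three rings B, three C–C bonds and three stereocentres. The precursor is a benzyl-protected, B-ring-free trimer of 2-acetoxychromans linked C4→C8 that holds C4 of unit 1, C3 and C4 of unit 2 and C3 of unit 3. It is built from lactones by glycolate aldol additions, a tethered Friedel–Crafts closure and one conjugate arylation.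

Key step: step 16

Conventions and remarks
- Flavan numbering is used for every unit: O1, C2, C3, C4, ring A = C4a–C8a, ring B on C2, ring C = the pyran ring. Unit 1 is the upper unit without O3 and O5, unit 2 the middle unit, unit 3 the lower unit.
- Assumption: 5-(benzyloxy)-2-bromophenol is bought; otherwise it would be made by mono-O-benzylation of 4-bromoresorcinol.
- The trichlorotitanium enolate 7 is generated from 6 in two separate flasks by the same protocol, in step 4 and again in step 8; it is entered where it first forms.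
- Step 16 consumes three equivalents of 26 per molecule of 24, one for each C2.
- Design of the key-step substrate: O3 of units 2 and 3 carries a non-participating benzyl ether, because an acyl group would steer C2 trans. The three leaving groups are anomeric acetates made by acetylating the aluminium hemiacetals directly, so no free lactol ever faces the phenol oxygen of its neighbour. The substrate is used as an anomeric mixture (one anomer is drawn), and its four fixed stereocentres map one-to-one onto the target.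

Step 1
Reactants: 1 2,4,6-trihydroxybenzaldehyde
Product: 2 4,6-bis(benzyloxy)-2-hydroxybenzaldehyde
Conditions: BnBr (2.1 equiv), K2CO3, DMF, 0 °C to rt
Reagents that add atoms: benzyl bromide, BrCc1ccccc1
Why: Williamson etherification should alkylate the 4-OH and one ortho OH, while the remaining ortho OH (the later O1), held in a hydrogen bond to the formyl oxygen, stays free.

Step 2
Reactants: 2 4,6-bis(benzyloxy)-2-hydroxybenzaldehyde
Product: 3 4,6-bis(benzyloxy)-2-[(tert-butyldimethylsilyl)oxy]benzaldehyde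
Conditions: TBSCl, imidazole, DMF, 40 °C
Reagents that add atoms: tert-butyldimethylsilyl chloride, CC(C)(C)[Si](C)(C)Cl
Why: Silyl ether formation masks the phenol so that the aldehyde can enter a titanium aldol addition and O1 can be released later by fluoride.

Step 3
Reactants: 4 (R)-4-benzyl-1,3-thiazolidine-2-thione; 5 (benzyloxy)acetyl chloride
Product: 6 (R)-4-benzyl-3-[(benzyloxy)acetyl]-1,3-thiazolidine-2-thione
Conditions: Et3N, DMAP (cat.), CH2Cl2, 0 °C
Reagents that add atoms: none
Why: N-Acylation of the thiazolidinethione with the acid chloride gives the chiral glycolate imide that supplies C2, C3 and the benzylated O3 of units 2 and 3.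

Step 4
Reactants: 6 (R)-4-benzyl-3-[(benzyloxy)acetyl]-1,3-thiazolidine-2-thione; 3 4,6-bis(benzyloxy)-2-[(tert-butyldimethylsilyl)oxy]benzaldehyde
Product: 8 (R)-4-benzyl-3-{(2R,3S)-2-(benzyloxy)-3-[2,4-bis(benzyloxy)-6-(tert-butyldimethylsilyloxy)phenyl]-3-hydroxypropanoyl}-1,3-thiazolidine-2-thione, via trichlorotitanium enolate 7 (not isolated)
Conditions: 6, TiCl4 (1.05 equiv), i-Pr2NEt (1.1 equiv), NMP (1 equiv), CH2Cl2, 0 °C; then 3, −78 to 0 °C
Reagents that add atoms: none
Why: Evans-syn titanium-enolate glycolate aldol addition, in which the (R)-auxiliary shields one face of the Z-enolate and sets the benzyloxy-bearing carbon as R (the later C3 of unit 3), while the carbinol centre is removed in step 5.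

Step 5
Reactants: 8 the aldol adduct of step 4
Product: 9 (R)-4-benzyl-3-{(2R)-2-(benzyloxy)-3-[2,4-bis(benzyloxy)-6-(tert-butyldimethylsilyloxy)phenyl]propanoyl}-1,3-thiazolidine-2-thione
Conditions: Et3SiH (5 equiv), CF3CO2H (5 equiv), CH2Cl2, −20 °C
Reagents that add atoms: none
Why: Ionic hydrogenation: the 2,4,6-trioxygenated benzylic alcohol ionises readily and the cation is reduced by hydride transfer from the silane, giving the C4 methylene of unit 3 without touching the α-stereocentre.

Step 6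
Reactants: 9 the deoxygenated imide of step 5
Product: 10 (3R)-3,5,7-tris(benzyloxy)chroman-2-one (unit 3 lactone)
Conditions: Bu4NF, AcOH, THF, 0 °C to rt
Reagents that add atoms: none
Why: Fluoride desilylation frees the phenol, which closes ring C by intramolecular acyl transfer (lactonisation) with loss of the thiazolidinethione, the acetic acid buffer guarding C3 against epimerisation.

Step 7
Reactants: 10 (3R)-3,5,7-tris(benzyloxy)chroman-2-one
Product: 12 (3R)-3,5,7-tris(benzyloxy)-2-oxochromane-8-carbaldehyde, via iminium chloride 11 (not isolated)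
Conditions: POCl3, DMF, 0 to 60 °C; then H2O, 0 °C
Reagents that add atoms: N,N-dimethylformamide, CN(C)C=O; water, O
Why: Vilsmeier–Haack formylation should go to C8, which is para to the 5-benzyloxy group and flanked by the small lactone oxygen, and not to C6, which lies between two benzyloxy groups and is para only to the weakly donating acyloxy oxygen.

Step 8
Reactants: 12 (3R)-3,5,7-tris(benzyloxy)-2-oxochromane-8-carbaldehyde; 6 (R)-4-benzyl-3-[(benzyloxy)acetyl]-1,3-thiazolidine-2-thione (enolised in the flask by the protocol of step 4)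
Product: 13 (R)-4-benzyl-3-{(2R,3S)-2-(benzyloxy)-3-hydroxy-3-[(3R)-3,5,7-tris(benzyloxy)-2-oxochroman-8-yl]propanoyl}-1,3-thiazolidine-2-thione
Conditions: 6, TiCl4 (1.05 equiv), i-Pr2NEt (1.1 equiv), NMP (1 equiv), CH2Cl2, 0 °C (enolisation as in step 4); then 12, −78 to −20 °C
Reagents that add atoms: none
Why: A second Evans-syn titanium glycolate aldol addition with the preformed enolate (no free base, so the lactone is not enolised) sets C3 of unit 2 as R and joins the later C4 of unit 2 to C8 of unit 3; the carbinol centre is ionised in step 11.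

Step 9
Reactants: 2 4,6-bis(benzyloxy)-2-hydroxybenzaldehyde; 14 methyl (triphenylphosphoranylidene)acetate
Product: 15 methyl (2E)-3-[2,4-bis(benzyloxy)-6-hydroxyphenyl]prop-2-enoate
Conditions: toluene, 80 °C
Reagents that add atoms: none
Why: Wittig olefination with a stabilised ylide gives the E-acrylate at the later C8 of unit 2 and leaves the phenol (the later O1 of unit 2) free.

Step 10
Reactants: 13 the aldol adduct of step 8; 15 methyl (2E)-3-[2,4-bis(benzyloxy)-6-hydroxyphenyl]prop-2-enoate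
Product: 16 3,5-bis(benzyloxy)-2-[(1E)-3-methoxy-3-oxoprop-1-enyl]phenyl (2R,3S)-2-(benzyloxy)-3-hydroxy-3-[(3R)-3,5,7-tris(benzyloxy)-2-oxochroman-8-yl]propanoate
Conditions: 15 (2 equiv), DMAP (0.3 equiv), CH2Cl2, rt
Reagents that add atoms: none
Why: DMAP-catalysed acyl transfer from the activated N-acylthiazolidinethione to the phenol (esterification) ties the glycolate chain to O1 of unit 2 and releases the auxiliary, the aryl lactone being far less electrophilic.

Step 11
Reactants: 16 the aryl ester of step 10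
Product: 17 methyl (2E)-3-{(3R,4S)-3,5,7-tris(benzyloxy)-2-oxo-4-[(3R)-3,5,7-tris(benzyloxy)-2-oxochroman-8-yl]chroman-8-yl}prop-2-enoate (bis-lactone, unit 2 3,4-trans)
Conditions: BF3·OEt2 (0.3 equiv), 4 Å molecular sieves, CH2Cl2, −40 to 0 °C
Reagents that add atoms: none
Why: Intramolecular Friedel–Crafts alkylation: the benzylic cation at the later C4 of unit 2 is trapped by the tethered ring at its only free position ortho to the ester oxygen, and allylic 1,3-strain holds H3 in the cation plane so that the arene adds anti to the O3 benzyl ether, giving the 3,4-trans lactone (4S).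

Step 12
Reactants: 18 5-(benzyloxy)-2-bromophenol
Product: 20 [4-(benzyloxy)-2-hydroxyphenyl]boronic acid, via dilithio phenolate 19 (not isolated)
Conditions: n-BuLi (2.2 equiv), THF, −78 °C; then B(OiPr)3; then aq. NH4Cl
Reagents that add atoms: triisopropyl borate, CC(C)OB(OC(C)C)OC(C)C; water, O
Why: Deprotonation and bromine–lithium exchange followed by a borate quench (lithiation–borylation) gives the ortho-hydroxyarylboronic acid that becomes ring A of unit 1.

Step 13
Reactants: 17 the bis-lactone acrylate of step 11; 20 [4-(benzyloxy)-2-hydroxyphenyl]boronic acid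
Product: 22 (4R)-7-(benzyloxy)-4-{(3R,4S)-3,5,7-tris(benzyloxy)-2-oxo-4-[(3R)-3,5,7-tris(benzyloxy)-2-oxochroman-8-yl]chroman-8-yl}chroman-2-one (tris-lactone), via hydroxy ester adduct 21 (not isolated)
Conditions: 20 (5 equiv), Rh(acac)(C2H4)2 (5 mol%), (S)-BINAP (6 mol%), dioxane/H2O (10:1), 100 °C; then TsOH·H2O (10 mol%), toluene, 80 °C
Reagents that add atoms: none
Why: Hayashi–Miyaura rhodium-catalysed asymmetric 1,4-addition, in which (S)-BINAP directs the aryl group to the α-si face of the E-acrylate and so sets C4 of unit 1 as R (the antipodal ligand would be used if a model cinnamate showed the opposite sense), followed by acid-catalysed lactonisation of the ortho phenol onto the methyl ester.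

Step 14
Reactants: 22 the tris-lactone of step 13
Product: 24 tris(chroman-2-yl acetate): (4R)-2-acetoxy-7-(benzyloxy)chroman-4-yl on C8 of (3R,4S)-2-acetoxy-3,5,7-tris(benzyloxy)chroman, whose C4 bears C8 of (3R)-2-acetoxy-3,5,7-tris(benzyloxy)chroman (anomeric mixture, one anomer drawn), via tris(diisobutylaluminium hemiacetal) 23 (not isolated)
Conditions: i-Bu2AlH (3.6 equiv), CH2Cl2, −78 °C; then pyridine, DMAP, Ac2O, −78 to −20 °C
Reagents that add atoms: acetic anhydride, CC(=O)OC(C)=O
Why: Reductive acetylation: i-Bu2AlH adds once to each aryl lactone at −78 °C and the aluminium hemiacetals are acetylated in the same flask, so no free lactol can open and be captured by the phenol oxygen of the neighbouring unit; C3 and C4 are untouched.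

Step 15
Reactants: 25 [4-(benzyloxy)phenyl]boronic acid
Product: 26 potassium [4-(benzyloxy)phenyl]trifluoroborate
Conditions: KHF2, MeOH/H2O, rt
Reagents that add atoms: potassium hydrogen difluoride, F.[F-].[K+]
Why: Fluoride exchange on boron (trifluoroborate formation) gives a bench-stable aryl donor that releases the reactive aryldifluoroborane only when BF3 is added.

Step 16
Reactants: 24 the tris(chroman-2-yl acetate) of step 14; 26 potassium [4-(benzyloxy)phenyl]trifluoroborate (three equivalents are consumed, one per C2)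
Product: 27 deca-O-benzyl trimer: (2S,4R)-7-(benzyloxy)-2-[4-(benzyloxy)phenyl]chroman-4-yl on C8 of (2R,3R,4S)-3,5,7-tris(benzyloxy)-2-[4-(benzyloxy)phenyl]chroman, whose C4 bears C8 of (2R,3R)-3,5,7-tris(benzyloxy)-2-[4-(benzyloxy)phenyl]chroman
Conditions: 26 (9 equiv), BF3·OEt2 (12 equiv), 4 Å molecular sieves, CH2Cl2/MeCN (5:1), −40 to 0 °C
Reagents that add atoms: potassium [4-(benzyloxy)phenyl]trifluoroborate 26 (second and third equivalents), [K+].F[B-](F)(F)c1ccc(OCc2ccccc2)cc1
Why: Proposed new method: BF3 takes fluoride from 26 to give the aryldifluoroborane and ionises each anomeric acetate to a benzopyranyl oxocarbenium ion (O1=C2), to which the boron-bound aryl group is transferred ipso, the closest known reactions being single BF3-promoted additions of potassium organotrifluoroborates to cyclic oxocarbenium ions from 2H-chromene and pyranyl acetals and Lewis-acid C-glycosylation of anomeric acetates. No ring is closed, and the three C2–C1′ bonds and the three C2 stereocentres form under substrate control. In units 1 and 2 the C4 aryl group shields its own face, where a chair-like axial attack would be 1,3-diaxial to it, so the aryl group enters anti to it (2,4-trans). In units 2 and 3 the non-participating O3 benzyl ether takes the pseudoequatorial position of the half-chair cation, so axial attack gives the 2,3-cis product, and the ether oxygen can also hold the Lewis-acidic borane on its own face, both effects agreeing in unit 2 while unit 3 depends on the O3 effect alone. The step needs arylation at C2 to outrun capture of the cations by the benzyloxy-substituted rings A and loss of H3, which the large excess of borane, the low temperature, the hindered C6 positions and the absence of any acyl group at O3 should secure. Ipso transfer is fixed by the boron substituent, and the benzyl ethers and C4–C8 bonds should tolerate BF3·OEt2 below 0 °C.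

Step 17
Reactants: 27 the deca-O-benzyl trimer of step 16
Product: 28 CNP0257624.1, (2S)-4′,7-dihydroxyflavan-(4→8)-epiafzelechin-(4→8)-epiafzelechin with unit 1 (2S,4R), unit 2 (2R,3R,4S) and unit 3 (2R,3R)
Conditions: H2 (1 atm), Pd(OH)2/C, THF/MeOH (1:1), rt
Reagents that add atoms: none
Why: Catalytic hydrogenolysis removes the ten benzyl ethers in one operation and should leave the stereocentres and the C2–O1 and C4–C8 bonds intact at 1 atm and room temperature.

Compound list
1 | 2,4,6-trihydroxybenzaldehyde | O=Cc1c(O)cc(O)cc1O | starting material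
2 | 4,6-bis(benzyloxy)-2-hydroxybenzaldehyde | O=Cc1c(O)cc(OCc2ccccc2)cc1OCc1ccccc1 | intermediate
3 | 4,6-bis(benzyloxy)-2-[(tert-butyldimethylsilyl)oxy]benzaldehyde | O=Cc1c(O[Si](C)(C)C(C)(C)C)cc(OCc2ccccc2)cc1OCc1ccccc1 | intermediate
4 | (R)-4-benzyl-1,3-thiazolidine-2-thione | S=C1N[C@H](Cc2ccccc2)CS1 | starting material
5 | (benzyloxy)acetyl chloride | O=C(Cl)COCc1ccccc1 | starting material
6 | (R)-4-benzyl-3-[(benzyloxy)acetyl]-1,3-thiazolidine-2-thione | O=C(COCc1ccccc1)N1C(=S)SC[C@H]1Cc1ccccc1 | intermediate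
7 | trichlorotitanium Z-enolate of 6 (not isolated; generated in step 4 and again, by the same protocol, in step 8) | Cl[Ti](Cl)(Cl)O/C(=C\OCc1ccccc1)N1C(=S)SC[C@H]1Cc1ccccc1 | intermediate
8 | (R)-4-benzyl-3-{(2R,3S)-2-(benzyloxy)-3-[2,4-bis(benzyloxy)-6-(tert-butyldimethylsilyloxy)phenyl]-3-hydroxypropanoyl}-1,3-thiazolidine-2-thione | O=C([C@H](OCc1ccccc1)[C@@H](O)c1c(O[Si](C)(C)C(C)(C)C)cc(OCc2ccccc2)cc1OCc1ccccc1)N1C(=S)SC[C@H]1Cc1ccccc1 | intermediate
9 | (R)-4-benzyl-3-{(2R)-2-(benzyloxy)-3-[2,4-bis(benzyloxy)-6-(tert-butyldimethylsilyloxy)phenyl]propanoyl}-1,3-thiazolidine-2-thione | O=C([C@H](OCc1ccccc1)Cc1c(O[Si](C)(C)C(C)(C)C)cc(OCc2ccccc2)cc1OCc1ccccc1)N1C(=S)SC[C@H]1Cc1ccccc1 | intermediate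
10 | (3R)-3,5,7-tris(benzyloxy)chroman-2-one | O=C1Oc2cc(OCc3ccccc3)cc(OCc3ccccc3)c2C[C@H]1OCc1ccccc1 | intermediate
11 | N-{[(3R)-3,5,7-tris(benzyloxy)-2-oxochroman-8-yl]methylidene}-N-methylmethanaminium chloride (not isolated) | C[N+](C)=Cc1c(OCc2ccccc2)cc(OCc2ccccc2)c2c1OC(=O)[C@H](OCc1ccccc1)C2.[Cl-] | intermediate
12 | (3R)-3,5,7-tris(benzyloxy)-2-oxochromane-8-carbaldehyde | O=Cc1c(OCc2ccccc2)cc(OCc2ccccc2)c2c1OC(=O)[C@H](OCc1ccccc1)C2 | intermediate
13 | (R)-4-benzyl-3-{(2R,3S)-2-(benzyloxy)-3-hydroxy-3-[(3R)-3,5,7-tris(benzyloxy)-2-oxochroman-8-yl]propanoyl}-1,3-thiazolidine-2-thione | O=C([C@H](OCc1ccccc1)[C@@H](O)c1c(OCc2ccccc2)cc(OCc2ccccc2)c2c1OC(=O)[C@H](OCc1ccccc1)C2)N1C(=S)SC[C@H]1Cc1ccccc1 | intermediate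
14 | methyl (triphenylphosphoranylidene)acetate | COC(=O)C=P(c1ccccc1)(c1ccccc1)c1ccccc1 | starting material
15 | methyl (2E)-3-[2,4-bis(benzyloxy)-6-hydroxyphenyl]prop-2-enoate | COC(=O)/C=C/c1c(O)cc(OCc2ccccc2)cc1OCc1ccccc1 | intermediate
16 | 3,5-bis(benzyloxy)-2-[(1E)-3-methoxy-3-oxoprop-1-enyl]phenyl (2R,3S)-2-(benzyloxy)-3-hydroxy-3-[(3R)-3,5,7-tris(benzyloxy)-2-oxochroman-8-yl]propanoate | COC(=O)/C=C/c1c(OC(=O)[C@H](OCc2ccccc2)[C@@H](O)c2c(OCc3ccccc3)cc(OCc3ccccc3)c3c2OC(=O)[C@H](OCc2ccccc2)C3)cc(OCc2ccccc2)cc1OCc1ccccc1 | intermediate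
17 | methyl (2E)-3-{(3R,4S)-3,5,7-tris(benzyloxy)-2-oxo-4-[(3R)-3,5,7-tris(benzyloxy)-2-oxochroman-8-yl]chroman-8-yl}prop-2-enoate | COC(=O)/C=C/c1c(OCc2ccccc2)cc(OCc2ccccc2)c2c1OC(=O)[C@H](OCc1ccccc1)[C@H]2c1c(OCc2ccccc2)cc(OCc2ccccc2)c2c1OC(=O)[C@H](OCc1ccccc1)C2 | intermediate
18 | 5-(benzyloxy)-2-bromophenol | Oc1cc(OCc2ccccc2)ccc1Br | starting material
19 | lithium 5-(benzyloxy)-2-lithiophenolate (not isolated) | [Li]Oc1cc(OCc2ccccc2)ccc1[Li] | intermediate
20 | [4-(benzyloxy)-2-hydroxyphenyl]boronic acid | OB(O)c1ccc(OCc2ccccc2)cc1O | intermediate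
21 | methyl (3R)-3-[4-(benzyloxy)-2-hydroxyphenyl]-3-{(3R,4S)-3,5,7-tris(benzyloxy)-2-oxo-4-[(3R)-3,5,7-tris(benzyloxy)-2-oxochroman-8-yl]chroman-8-yl}propanoate (not isolated) | COC(=O)C[C@@H](c1c(OCc2ccccc2)cc(OCc2ccccc2)c2c1OC(=O)[C@H](OCc1ccccc1)[C@H]2c1c(OCc2ccccc2)cc(OCc2ccccc2)c2c1OC(=O)[C@H](OCc1ccccc1)C2)c1ccc(OCc2ccccc2)cc1O | intermediate
22 | (4R)-7-(benzyloxy)-4-{(3R,4S)-3,5,7-tris(benzyloxy)-2-oxo-4-[(3R)-3,5,7-tris(benzyloxy)-2-oxochroman-8-yl]chroman-8-yl}chroman-2-one | O=C1C[C@@H](c2c(OCc3ccccc3)cc(OCc3ccccc3)c3c2OC(=O)[C@H](OCc2ccccc2)[C@H]3c2c(OCc3ccccc3)cc(OCc3ccccc3)c3c2OC(=O)[C@H](OCc2ccccc2)C3)c2ccc(OCc3ccccc3)cc2O1 | intermediate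
23 | tris(diisobutylaluminium hemiacetal) of 22, each C2 bearing H and OAl(i-Bu)2 (not isolated) | CC(C)C[Al](CC(C)C)OC1C[C@@H](c2c(OCc3ccccc3)cc(OCc3ccccc3)c3c2OC(O[Al](CC(C)C)CC(C)C)[C@H](OCc2ccccc2)[C@H]3c2c(OCc3ccccc3)cc(OCc3ccccc3)c3c2OC(O[Al](CC(C)C)CC(C)C)[C@H](OCc2ccccc2)C3)c2ccc(OCc3ccccc3)cc2O1 | intermediate
24 | tris(chroman-2-yl acetate), unit 1 (4R), unit 2 (3R,4S), unit 3 (3R), anomeric mixture with one anomer drawn | CC(=O)O[C@H]1C[C@@H](c3c(OCc9ccccc9)cc(OCc9ccccc9)c4c3O[C@@H](OC(C)=O)[C@H](OCc9ccccc9)[C@H]4c3c(OCc9ccccc9)cc(OCc9ccccc9)c4c3O[C@@H](OC(C)=O)[C@H](OCc9ccccc9)C4)c2ccc(OCc9ccccc9)cc2O1 | intermediate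
25 | [4-(benzyloxy)phenyl]boronic acid | OB(O)c1ccc(OCc2ccccc2)cc1 | starting material
26 | potassium [4-(benzyloxy)phenyl]trifluoroborate | [K+].F[B-](F)(F)c1ccc(OCc2ccccc2)cc1 | intermediate
27 | deca-O-benzyl trimer, unit 1 (2S,4R), unit 2 (2R,3R,4S), unit 3 (2R,3R) | O(Cc9ccccc9)c1ccc([C@@H]2C[C@@H](c3c(OCc9ccccc9)cc(OCc9ccccc9)c4c3O[C@H](c3ccc(OCc9ccccc9)cc3)[C@H](OCc9ccccc9)[C@H]4c3c(OCc9ccccc9)cc(OCc9ccccc9)c4c3O[C@H](c3ccc(OCc9ccccc9)cc3)[C@H](OCc9ccccc9)C4)c3ccc(OCc9ccccc9)cc3O2)cc1 | intermediate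
28 | CNP0257624.1 | Oc1ccc([C@@H]2C[C@@H](c3c(O)cc(O)c4c3O[C@H](c3ccc(O)cc3)[C@H](O)[C@H]4c3c(O)cc(O)c4c3O[C@H](c3ccc(O)cc3)[C@H](O)C4)c3ccc(O)cc3O2)cc1 | target

Total step count: 17. Longest linear sequence: 13 steps (1, 2, 4, 5, 6, 7, 8, 10, 11, 13, 14, 16, 17).

Steps most likely to fail

1. Step 16. The aryldifluoroborane may transfer its aryl group too slowly, so that the oxocarbenium ions are captured by the electron-rich rings A or lose H3 and the threefold arylation stalls at mixtures. The fallback uses the known substitution of anomeric sulfones by organozinc reagents under ZnBr2, a milder Lewis acid with a more nucleophilic aryl donor. It sets out from 24: exchange of the three acetates with PhSO2H and MgBr2·OEt2 in CH2Cl2 at 0 °C would give the tris(2-phenylsulfonylchroman) F1. Treatment with 4-(benzyloxy)phenylzinc bromide F2 (from 4-(benzyloxy)phenylmagnesium bromide and ZnBr2) in THF at rt would then deliver the three aryl groups through the same cations and with the same substrate control, coming back to the route at 27.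

2. Step 13. Insertion of the hindered, electron-rich β-aryl acrylate into the aryl–rhodium bond may be slower than protodeboronation, or the catalyst may not override the substrate in facial selectivity. The fallback builds ring C of unit 1 by the aldol/tethered Friedel–Crafts logic already used for unit 2, with a removable chlorine as the stereochemical relay. It sets out from 17: Lemieux–Johnson cleavage of the acrylate (OsO4 cat., NaIO4, 2,6-lutidine, dioxane/H2O) would give the bis-lactone 8-carbaldehyde F3. Evans-syn titanium aldol addition of (R)-4-benzyl-3-(chloroacetyl)-1,3-thiazolidine-2-thione F4 (from 4 and chloroacetyl chloride) would give the chlorohydrin imide F5. DMAP-catalysed acyl transfer to 3-(benzyloxy)phenol would give the aryl ester F6. BF3·OEt2-catalysed ring closure para to the benzyloxy group and anti to chlorine would give the 3-chloro tris-lactone F7. Zn in AcOH would remove the chlorine and come back to the route at 22.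

3. Step 7. Formylation may occur at C6 as well as C8 (poor regioselectivity). The fallback formylates ortho to a free phenol, where only one position is open. It sets out from 9: methanolysis of the imide (MeOH, imidazole) would give the methyl ester F8. Bu4NF/AcOH would give the phenol F9. MgCl2, Et3N and paraformaldehyde in MeCN at reflux, which formylate only ortho to the phenol, would give the salicylaldehyde F10. TsOH-catalysed lactonisation in toluene at 80 °C would come back to the route at 12.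

Further compounds
F1 | step 16 | tris(2-phenylsulfonylchroman) analogue of 24 (each anomeric acetate replaced by PhSO2, anomeric mixture) | O=S(=O)(c1ccccc1)C1C[C@@H](c2c(OCc3ccccc3)cc(OCc3ccccc3)c3c2OC(S(=O)(=O)c2ccccc2)[C@H](OCc2ccccc2)[C@H]3c2c(OCc3ccccc3)cc(OCc3ccccc3)c3c2OC(S(=O)(=O)c2ccccc2)[C@H](OCc2ccccc2)C3)c2ccc(OCc3ccccc3)cc2O1
F2 | step 16 | 4-(benzyloxy)phenylzinc bromide | Br[Zn]c1ccc(OCc2ccccc2)cc1
F3 | step 13 | (3R,4S)-3,5,7-tris(benzyloxy)-2-oxo-4-[(3R)-3,5,7-tris(benzyloxy)-2-oxochroman-8-yl]chromane-8-carbaldehyde | O=Cc1c(OCc2ccccc2)cc(OCc2ccccc2)c2c1OC(=O)[C@H](OCc1ccccc1)[C@H]2c1c(OCc2ccccc2)cc(OCc2ccccc2)c2c1OC(=O)[C@H](OCc1ccccc1)C2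
F4 | step 13 | (R)-4-benzyl-3-(chloroacetyl)-1,3-thiazolidine-2-thione | O=C(CCl)N1C(=S)SC[C@H]1Cc1ccccc1
F5 | step 13 | (R)-4-benzyl-3-[(2R,3S)-2-chloro-3-hydroxy-3-(bis-lactone-8-yl)propanoyl]-1,3-thiazolidine-2-thione | O=C([C@H](Cl)[C@@H](O)c1c(OCc2ccccc2)cc(OCc2ccccc2)c2c1OC(=O)[C@H](OCc1ccccc1)[C@H]2c1c(OCc2ccccc2)cc(OCc2ccccc2)c2c1OC(=O)[C@H](OCc1ccccc1)C2)N1C(=S)SC[C@H]1Cc1ccccc1
F6 | step 13 | 3-(benzyloxy)phenyl (2R,3S)-2-chloro-3-hydroxy-3-(bis-lactone-8-yl)propanoate | O=C(Oc1cccc(OCc2ccccc2)c1)[C@H](Cl)[C@@H](O)c1c(OCc2ccccc2)cc(OCc2ccccc2)c2c1OC(=O)[C@H](OCc1ccccc1)[C@H]2c1c(OCc2ccccc2)cc(OCc2ccccc2)c2c1OC(=O)[C@H](OCc1ccccc1)C2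
F7 | step 13 | 3-chloro derivative of 22 (unit 1: 3-Cl trans to the C4 aryl) | O=C1[C@H](Cl)[C@@H](c2c(OCc3ccccc3)cc(OCc3ccccc3)c3c2OC(=O)[C@H](OCc2ccccc2)[C@H]3c2c(OCc3ccccc3)cc(OCc3ccccc3)c3c2OC(=O)[C@H](OCc2ccccc2)C3)c2ccc(OCc3ccccc3)cc2O1
F8 | step 7 | methyl (2R)-2-(benzyloxy)-3-[2,4-bis(benzyloxy)-6-(tert-butyldimethylsilyloxy)phenyl]propanoate | COC(=O)[C@H](OCc1ccccc1)Cc1c(O[Si](C)(C)C(C)(C)C)cc(OCc2ccccc2)cc1OCc1ccccc1
F9 | step 7 | methyl (2R)-2-(benzyloxy)-3-[2,4-bis(benzyloxy)-6-hydroxyphenyl]propanoate | COC(=O)[C@H](OCc1ccccc1)Cc1c(O)cc(OCc2ccccc2)cc1OCc1ccccc1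
F10 | step 7 | methyl (2R)-2-(benzyloxy)-3-[4,6-bis(benzyloxy)-3-formyl-2-hydroxyphenyl]propanoate | COC(=O)[C@H](OCc1ccccc1)Cc1c(O)c(C=O)c(OCc2ccccc2)cc1OCc1ccccc1
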